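**Retrosynthetic overview**

1. Labels: C1 = ring-fusion carbon bearing CH3; C2, C3 = cyclopentane CH2; C4 = C(OH)(iPr); C5 = ring-fusion CH; C6 = CH–O–anisoyl; C7 = CH2; C8–C9 = epoxide (CH3 on C8); C10 = CH2. Rings: cyclopentane C1–C5, cycloheptane C5–C6–C7–C8–C9–C10–C1, oxirane C8–C9–O.
2. Feature: the angular methyl on C1 lies β to the oxygen-bearing C4, and C5 between them carries the carbinol carbon C6. This is the pattern left by β-methylation and α-aldol reaction of a cyclopentenone, so C1–CH3 and C5–C6 are cut together (3-allylcyclopentenone + Me3Al + ketal-protected 3-oxobutanal).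
3. Later bonds: C4–iPr (organocerium addition anti to the C5 arm); C8=C9 (ring-closing metathesis of the C1 allyl group with a methallyl group made from the unmasked methyl ketone); epoxide oxygen (delivered by the free C6–OH); C6–O ester last.
4. Ring order: cyclopentane bought in with 3-ethoxycyclopentenone; cycloheptene closed in step 8; oxirane formed in step 10.

Key step: step 3

Remark: the antipode of the chiral NHC ligand is assumed to be the one that sends methyl to the Si face of the β-carbon of 4 (R at C1); the labels C1–C10 above are used throughout.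

**Route**

Step 1
Reactants: 1 3-ethoxycyclopent-2-en-1-one; 2 allylmagnesium bromide
Product: 4 3-(prop-2-en-1-yl)cyclopent-2-en-1-one, via magnesium alkoxide adduct 3 (not isolated)
Conditions: THF, 0 °C; then 1 M aq. HCl, 0 °C, short contact
Reagents that add atoms: water, O
Why: Stork–Danheiser alkylative carbonyl transposition, in which 1,2-addition of the Grignard reagent to the vinylogous ester and acid-promoted loss of ethanol from the tertiary allylic alkoxide should give the β-allyl enone, the brief cold acid treatment keeping the skipped alkene out of conjugation.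

Step 2
Reactants: 5 ethyl 2-(2-methyl-1,3-dioxolan-2-yl)acetate
Product: 7 2-(2-methyl-1,3-dioxolan-2-yl)acetaldehyde, via aluminium hemiacetal 6 (not isolated)
Conditions: DIBAL-H (1.05 equiv), CH2Cl2, −78 °C; MeOH, then aq. Rochelle salt; used at once
Reagents that add atoms: none
Why: Partial reduction of an ester with DIBAL-H at −78 °C, where the tetrahedral aluminium hemiacetal (held by the neighbouring ketal oxygen) should persist until work-up and then release the aldehyde.

Step 3
Reactants: 4 3-(prop-2-en-1-yl)cyclopent-2-en-1-one; 8 trimethylaluminium; 7 2-(2-methyl-1,3-dioxolan-2-yl)acetaldehyde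
Product: 10 (2S,3R)-2-[(1S)-1-hydroxy-2-(2-methyl-1,3-dioxolan-2-yl)ethyl]-3-methyl-3-(prop-2-en-1-yl)cyclopentan-1-one, via dimethylaluminium enolate 9 (not isolated)
Conditions: Cu(OTf)2 (5 mol %), chiral sulfonate-bearing NHC–Ag(I) complex (2.5 mol %), 8 (1.5 equiv), THF, −78 °C; then 7 (2 equiv), −78 → −40 °C; aq. Rochelle salt
Reagents that add atoms: none
Why: Methyl passes from aluminium to the chiral NHC–copper centre, which adds it to the β-carbon C1 of enone 4 (π-complex, Cu(III) alkyl, reductive elimination) and leaves the regiodefined dimethylaluminium enolate 9 (C4–O–Al, C4=C5); 9 then adds through C5 to the aluminium-bound aldehyde 7 in a closed six-membered Zimmerman–Traxler transition state, so that C1–CH3 and C5–C6 are made in one flask. The closest known reaction type is this very one, copper-catalysed enantioselective conjugate addition of trialkylaluminium reagents to β-substituted cyclic enones with aldol trapping of the aluminium enolate, applied here to a new pair of partners. No ring is closed: the cyclopentane comes from 1 and the step adds two acyclic bonds. C1 is set by the catalyst (methyl to the Si face of the β-carbon, giving R), C5 by the substrate (the aldehyde comes in on the enolate face that carries the methyl group, away from the longer allyl arm, so that C6 and C10 are trans), and C6 by the chair transition state of the necessarily E-configured ring enolate with the aldehyde chain equatorial (anti aldol, 2S,1′S). The step needs 1,4- over 1,2-methylation (copper catalysis), enantioface selection (ligand), enolate-face selection (the allyl-versus-methyl size difference, the weakest control, so minor C5/C6 diastereomers are expected and are removed by chromatography here or after step 4) and anti over syn (tight aluminium-centred transition state at low temperature). Coordinating THF, −78 °C and an excess of 7 should keep residual trimethylaluminium from methylating the aldehyde or opening the dioxolane.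

Step 4
Reactants: 10 (2S,3R)-2-[(1S)-1-hydroxy-2-(2-methyl-1,3-dioxolan-2-yl)ethyl]-3-methyl-3-(prop-2-en-1-yl)cyclopentan-1-one
Product: 11 (2S,3R)-2-[(1S)-1-{[tert-butyl(dimethyl)silyl]oxy}-2-(2-methyl-1,3-dioxolan-2-yl)ethyl]-3-methyl-3-(prop-2-en-1-yl)cyclopentan-1-one
Conditions: TBSOTf (1.3 equiv), 2,6-lutidine, CH2Cl2, −78 °C
Reagents that add atoms: tert-butyldimethylsilyl trifluoromethanesulfonate, CC(C)(C)[Si](C)(C)OS(=O)(=O)C(F)(F)F
Why: Silylation of a secondary alcohol with a silyl triflate and a hindered pyridine base at low temperature should cap the C6 hydroxyl before retro-aldol cleavage or C5 epimerisation can occur and should leave the ketone and the dioxolane untouched.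

Step 5
Reactants: 11 (2S,3R)-2-[(1S)-1-{[tert-butyl(dimethyl)silyl]oxy}-2-(2-methyl-1,3-dioxolan-2-yl)ethyl]-3-methyl-3-(prop-2-en-1-yl)cyclopentan-1-one; 12 isopropylmagnesium chloride
Product: 13 (1R,2S,3R)-2-[(1S)-1-{[tert-butyl(dimethyl)silyl]oxy}-2-(2-methyl-1,3-dioxolan-2-yl)ethyl]-3-methyl-1-(propan-2-yl)-3-(prop-2-en-1-yl)cyclopentan-1-ol
Conditions: 12 and anhydrous CeCl3 (3 equiv each), THF, −78 → 0 °C; then H2O
Reagents that add atoms: none
Why: Imamoto organocerium 1,2-addition, in which the weakly basic, oxophilic isopropylcerium reagent should add to the hindered, enolisable C4 ketone instead of deprotonating it or transferring hydride, entering from the ring face opposite the bulky silyloxyalkyl arm on the adjacent C5 so that the new hydroxyl is cis to that arm (C4 = R).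

Step 6
Reactants: 13 (1R,2S,3R)-2-[(1S)-1-{[tert-butyl(dimethyl)silyl]oxy}-2-(2-methyl-1,3-dioxolan-2-yl)ethyl]-3-methyl-1-(propan-2-yl)-3-(prop-2-en-1-yl)cyclopentan-1-ol
Product: 14 (4S)-4-{[tert-butyl(dimethyl)silyl]oxy}-4-[(1S,2R,5R)-5-hydroxy-2-methyl-5-(propan-2-yl)-2-(prop-2-en-1-yl)cyclopentyl]butan-2-one
Conditions: PPTS (0.2 equiv), acetone/H2O (10:1), 50 °C
Reagents that add atoms: water, O
Why: Acid-catalysed hydrolysis of the dioxolane under conditions mild enough for the secondary TBS ether and the tertiary alcohol should free the methyl ketone, which may sit partly as its cyclic hemiketal with the C4 hydroxyl without consequence for the next step.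

Step 7
Reactants: 14 (4S)-4-{[tert-butyl(dimethyl)silyl]oxy}-4-[(1S,2R,5R)-5-hydroxy-2-methyl-5-(propan-2-yl)-2-(prop-2-en-1-yl)cyclopentyl]butan-2-one
Product: 15 (1R,2S,3R)-2-[(1S)-1-{[tert-butyl(dimethyl)silyl]oxy}-3-methylbut-3-en-1-yl]-3-methyl-1-(propan-2-yl)-3-(prop-2-en-1-yl)cyclopentan-1-ol
Conditions: Ph3PCH3Br (4 equiv), KHMDS (3.8 equiv), THF, 0 °C → rt
Reagents that add atoms: methyltriphenylphosphonium bromide, C[P+](c1ccccc1)(c1ccccc1)c1ccccc1.[Br-]
Why: Wittig methylenation of a methyl ketone with excess non-stabilised ylide (one equivalent is taken up by the hydroxyl/hemiketal) should give the 1,1-disubstituted alkene, and the slight excess of phosphonium salt over base leaves no free amide to eliminate the β-silyloxy group.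

Step 8
Reactants: 15 (1R,2S,3R)-2-[(1S)-1-{[tert-butyl(dimethyl)silyl]oxy}-3-methylbut-3-en-1-yl]-3-methyl-1-(propan-2-yl)-3-(prop-2-en-1-yl)cyclopentan-1-ol
Product: 16 (3R,3aS,4S,8aR)-4-{[tert-butyl(dimethyl)silyl]oxy}-6,8a-dimethyl-3-(propan-2-yl)-1,2,3,3a,4,5,8,8a-octahydroazulen-3-ol
Conditions: Grubbs second-generation catalyst (5 mol %), CH2Cl2 (5 mM), 40 °C
Reagents that add atoms: none
Why: Ring-closing metathesis joins the monosubstituted allyl alkene and the 1,1-disubstituted methallyl alkene into the trisubstituted C8=C9 cycloheptene with loss of ethene, the trans arrangement of the two arms on C1 and C5 fixing the trans ring fusion without creating a stereocentre.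

Step 9
Reactants: 16 (3R,3aS,4S,8aR)-4-{[tert-butyl(dimethyl)silyl]oxy}-6,8a-dimethyl-3-(propan-2-yl)-1,2,3,3a,4,5,8,8a-octahydroazulen-3-ol
Product: 17 (3R,3aS,4S,8aR)-6,8a-dimethyl-3-(propan-2-yl)-1,2,3,3a,4,5,8,8a-octahydroazulene-3,4-diol
Conditions: TBAF (3 equiv), THF, rt → 45 °C
Reagents that add atoms: none
Why: Fluoride-mediated cleavage of the secondary TBS ether, driven by the Si–F bond, should leave the tertiary alcohol and the alkene untouched and frees the homoallylic C6 hydroxyl needed as a directing group.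

Step 10
Reactants: 17 (3R,3aS,4S,8aR)-6,8a-dimethyl-3-(propan-2-yl)-1,2,3,3a,4,5,8,8a-octahydroazulene-3,4-diol
Product: 18 (3R,3aS,4S,6R,7S,8aR)-6,7-epoxy-6,8a-dimethyl-3-(propan-2-yl)decahydroazulene-3,4-diol
Conditions: VO(acac)2 (5 mol %), t-BuOOH (1.5 equiv, in decane), CH2Cl2, 0 °C → rt
Reagents that add atoms: tert-butyl hydroperoxide, CC(C)(C)OO
Why: Vanadium-catalysed hydroxyl-directed epoxidation, in which the vanadate ester of the homoallylic C6–OH should deliver oxygen to the alkene face syn to that hydroxyl, which is also the face away from the angular C1 methyl, setting C8 (R) and C9 (S) together while the tertiary C4–OH is too remote to compete.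

Step 11
Reactants: 18 (3R,3aS,4S,6R,7S,8aR)-6,7-epoxy-6,8a-dimethyl-3-(propan-2-yl)decahydroazulene-3,4-diol; 19 4-methoxybenzoyl chloride
Product: 20 (3R,3aS,4S,6R,7S,8aR)-6,7-epoxy-3-hydroxy-6,8a-dimethyl-3-(propan-2-yl)decahydroazulen-4-yl 4-methoxybenzoate
Conditions: 19 (1.5 equiv), Et3N, DMAP (0.2 equiv), CH2Cl2, 0 °C → rt
Reagents that add atoms: none
Why: DMAP-catalysed acyl transfer from the acid chloride should esterify the secondary C6 hydroxyl selectively, the fully substituted C4 hydroxyl being unreactive under these conditions and the basic medium sparing the epoxide.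

**Compound list**

1 | 3-ethoxycyclopent-2-en-1-one | CCOC1=CC(=O)CC1 | starting material
2 | allylmagnesium bromide | C=CC[Mg]Br | starting material
3 | bromomagnesium 3-ethoxy-1-(prop-2-en-1-yl)cyclopent-2-en-1-olate (racemic) | CCOC1=CC(CC=C)(O[Mg]Br)CC1 | intermediate (not isolated)
4 | 3-(prop-2-en-1-yl)cyclopent-2-en-1-one | C=CCC1=CC(=O)CC1 | intermediate
5 | ethyl 2-(2-methyl-1,3-dioxolan-2-yl)acetate | CCOC(=O)CC1(C)OCCO1 | starting material
6 | [1-ethoxy-2-(2-methyl-1,3-dioxolan-2-yl)ethoxy]bis(2-methylpropyl)alane (hemiacetal carbon undefined) | CCOC(CC1(C)OCCO1)O[Al](CC(C)C)CC(C)C | intermediate (not isolated)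
7 | 2-(2-methyl-1,3-dioxolan-2-yl)acetaldehyde | O=CCC1(C)OCCO1 | intermediate
8 | trimethylaluminium | C[Al](C)C | starting material
9 | dimethylaluminium (3R)-3-methyl-3-(prop-2-en-1-yl)cyclopent-1-en-1-olate | C[Al](C)OC1=C[C@@](C)(CC=C)CC1 | intermediate (not isolated)
10 | (2S,3R)-2-[(1S)-1-hydroxy-2-(2-methyl-1,3-dioxolan-2-yl)ethyl]-3-methyl-3-(prop-2-en-1-yl)cyclopentan-1-one | O=C1CC[C@](C)(CC=C)[C@H]1[C@@H](O)CC2(C)OCCO2 | intermediate
11 | (2S,3R)-2-[(1S)-1-{[tert-butyl(dimethyl)silyl]oxy}-2-(2-methyl-1,3-dioxolan-2-yl)ethyl]-3-methyl-3-(prop-2-en-1-yl)cyclopentan-1-one | O=C1CC[C@](C)(CC=C)[C@H]1[C@@H](O[Si](C)(C)C(C)(C)C)CC2(C)OCCO2 | intermediate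
12 | isopropylmagnesium chloride | CC(C)[Mg]Cl | starting material
13 | (1R,2S,3R)-2-[(1S)-1-{[tert-butyl(dimethyl)silyl]oxy}-2-(2-methyl-1,3-dioxolan-2-yl)ethyl]-3-methyl-1-(propan-2-yl)-3-(prop-2-en-1-yl)cyclopentan-1-ol | CC(C)[C@]1(O)CC[C@](C)(CC=C)[C@H]1[C@@H](O[Si](C)(C)C(C)(C)C)CC2(C)OCCO2 | intermediate
14 | (4S)-4-{[tert-butyl(dimethyl)silyl]oxy}-4-[(1S,2R,5R)-5-hydroxy-2-methyl-5-(propan-2-yl)-2-(prop-2-en-1-yl)cyclopentyl]butan-2-one | CC(C)[C@]1(O)CC[C@](C)(CC=C)[C@H]1[C@@H](O[Si](C)(C)C(C)(C)C)CC(C)=O | intermediate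
15 | (1R,2S,3R)-2-[(1S)-1-{[tert-butyl(dimethyl)silyl]oxy}-3-methylbut-3-en-1-yl]-3-methyl-1-(propan-2-yl)-3-(prop-2-en-1-yl)cyclopentan-1-ol | CC(C)[C@]1(O)CC[C@](C)(CC=C)[C@H]1[C@@H](O[Si](C)(C)C(C)(C)C)CC(C)=C | intermediate
16 | (3R,3aS,4S,8aR)-4-{[tert-butyl(dimethyl)silyl]oxy}-6,8a-dimethyl-3-(propan-2-yl)-1,2,3,3a,4,5,8,8a-octahydroazulen-3-ol | CC(C)(C)[Si](C)(C)O[C@H]2CC(C)=CC[C@@]3(C)CC[C@@](O)(C(C)C)[C@H]23 | intermediate
17 | (3R,3aS,4S,8aR)-6,8a-dimethyl-3-(propan-2-yl)-1,2,3,3a,4,5,8,8a-octahydroazulene-3,4-diol | O[C@H]2CC(C)=CC[C@@]3(C)CC[C@@](O)(C(C)C)[C@H]23 | intermediate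
18 | (3R,3aS,4S,6R,7S,8aR)-6,7-epoxy-6,8a-dimethyl-3-(propan-2-yl)decahydroazulene-3,4-diol | O[C@H]2C[C@@]3(C)O[C@H]3C[C@@]3(C)CC[C@@](O)(C(C)C)[C@H]23 | intermediate
19 | 4-methoxybenzoyl chloride | COc1ccc(C(Cl)=O)cc1 | starting material
20 | (3R,3aS,4S,6R,7S,8aR)-6,7-epoxy-3-hydroxy-6,8a-dimethyl-3-(propan-2-yl)decahydroazulen-4-yl 4-methoxybenzoate | COc1ccc(C(=O)O[C@H]2C[C@@]3(C)O[C@H]3C[C@@]3(C)CC[C@@](O)(C(C)C)[C@H]23)cc1 | target

**Step count**

Total: 11 steps. Longest linear sequence: 10 steps (steps 1 and 3–11); the aldehyde 7 is made in one step on a side branch.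

**Steps most likely to fail**

Step 3. The enolate may not discriminate well between its methyl-bearing and allyl-bearing faces. Residual trimethylaluminium may also consume the aldehyde or open its ketal, so that trapping is slow and unselective.
Fallback, setting out from 4: the conjugate methylation is run as in step 3, but enolate 9 is quenched with triethylsilyl triflate and the product is isolated as the silyl enol ether F1, on which the enantiomeric purity can be checked. F1 is cleaved with methyllithium (THF, 0 °C) to the regiodefined lithium enolate, which is transmetallated with ZnCl2 at −78 °C and combined with 7. The closed transition state of the zinc enolate should again give the anti aldol, now free of copper and organoaluminium residues and with a metal that can be varied to sharpen face selection. The route is rejoined at 10.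

Step 5. The hindered C4 ketone may be deprotonated or reduced by β-hydride transfer instead of being alkylated, and facial selectivity may erode.
Fallback, setting out from 11: isopropenylmagnesium bromide/CeCl3 (THF, −78 → 0 °C) supplies an sp2 nucleophile that has no β-hydride to transfer and is less basic; attack anti to the C5 arm should give the isopropenyl carbinol F2. Ketal hydrolysis as in step 6 should give the isopropenyl methyl ketone F3, and methylenation as in step 7 the triene F4. Ring-closing metathesis as in step 8 should give the bicyclic diene F5, since the isopropenyl group on the fully substituted carbinol carbon is a far poorer metathesis partner than the methallyl group. Chemoselective hydrogenation of the 1,1-disubstituted alkene of F5 over the trisubstituted ring alkene (H2, RhCl(PPh3)3, benzene, rt) brings the route back at 16.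

Step 10. Oxygen may be delivered to the wrong alkene face, or the Lewis-acidic metal may trigger transannular opening of the new epoxide by the C4 hydroxyl.
Fallback, setting out from 17: the order of the last two steps is reversed and the control element changed. Acylation with 19 (Et3N, DMAP, CH2Cl2) should give the unsaturated ester jaeschkeanadiol 4-methoxybenzoate F6. Epoxidation with buffered mCPBA (NaHCO3, CH2Cl2, 0 °C) then relies on steric approach anti to the angular C1 methyl and not on hydroxyl direction, and gives 20 directly.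

**Further compounds**

F1 | step 3 | silyl enol ether (R)-triethyl{[3-methyl-3-(prop-2-en-1-yl)cyclopent-1-en-1-yl]oxy}silane | CC[Si](CC)(CC)OC1=C[C@@](C)(CC=C)CC1
F2 | step 5 | isopropenyl carbinol (1S,2S,3R)-2-[(1S)-1-{[tert-butyl(dimethyl)silyl]oxy}-2-(2-methyl-1,3-dioxolan-2-yl)ethyl]-3-methyl-1-(prop-1-en-2-yl)-3-(prop-2-en-1-yl)cyclopentan-1-ol | C=C(C)[C@]1(O)CC[C@](C)(CC=C)[C@H]1[C@@H](O[Si](C)(C)C(C)(C)C)CC2(C)OCCO2
F3 | step 5 | isopropenyl methyl ketone (4S)-4-{[tert-butyl(dimethyl)silyl]oxy}-4-[(1S,2R,5S)-5-hydroxy-2-methyl-5-(prop-1-en-2-yl)-2-(prop-2-en-1-yl)cyclopentyl]butan-2-one | C=C(C)[C@]1(O)CC[C@](C)(CC=C)[C@H]1[C@@H](O[Si](C)(C)C(C)(C)C)CC(C)=O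
F4 | step 5 | triene (1S,2S,3R)-2-[(1S)-1-{[tert-butyl(dimethyl)silyl]oxy}-3-methylbut-3-en-1-yl]-3-methyl-1-(prop-1-en-2-yl)-3-(prop-2-en-1-yl)cyclopentan-1-ol | C=C(C)[C@]1(O)CC[C@](C)(CC=C)[C@H]1[C@@H](O[Si](C)(C)C(C)(C)C)CC(C)=C
F5 | step 5 | bicyclic diene (3S,3aS,4S,8aR)-4-{[tert-butyl(dimethyl)silyl]oxy}-6,8a-dimethyl-3-(prop-1-en-2-yl)-1,2,3,3a,4,5,8,8a-octahydroazulen-3-ol | CC(C)(C)[Si](C)(C)O[C@H]2CC(C)=CC[C@@]3(C)CC[C@@](O)(C(C)=C)[C@H]23
F6 | step 10 | jaeschkeanadiol 4-methoxybenzoate, (3R,3aS,4S,8aR)-3-hydroxy-6,8a-dimethyl-3-(propan-2-yl)-1,2,3,3a,4,5,8,8a-octahydroazulen-4-yl 4-methoxybenzoate | COc1ccc(C(=O)O[C@H]2CC(C)=CC[C@@]3(C)CC[C@@](O)(C(C)C)[C@H]23)cc1
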